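The product's excess can be reckoned at a fork: a substrate molecule either reacts or crosses to its mirror image.

| setting | cedar | flask |
|---|---|---|
| left-handed substrate | 1 mM | 1.0 mM |
| right-handed substrate | 1 mM | 1.0 mM |
| gas | 0.080 mM (held) | 0.080 mM (held) |
| free catalyst | 5 mol% | 5 mol% |
| racemization catalyst | 0.35 mol% | 0.7 mol% |
| remark | run made earlier |  |
| time |  | 12 min |

cedar run (percent of the left-handed substrate and right-handed substrate together charged)

| time / s | left-handed product / % | right-handed product / % | left-handed substrate / % |
|---|---|---|---|
| 10.0 | 3.1 | 0 | 46.5 |
| 12.0 | 4.1 | 0.1 | 45.8 |
| 30.0 | 9.3 | 0.7 | 42.5 |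
| 80.0 | 22.0 | 1.7 | 34.8 |

(scatter of a reading: 0.5 percentage points)

- free catalyst is single-handed; left-handed substrate and right-handed substrate are mirror images of each other, charged as a racemate, each of them at the stated concentration
- what was read earlier has a scatter of 0.5 percentage points, one standard deviation
- at the start none of the gas is in solution
- an excess is the difference of the two amounts in percent of their sum
- an excess is below zero if the other one leads
- no earlier run changes the charge of racemization catalyst; that part of a forecast is a guess

* left-handed product and right-handed product together, in percent of the left-handed substrate and right-handed substrate charged together, at 12 min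
* excess of left-handed product over right-handed product in the product at 12 min
* whether the exchange between left-handed substrate and right-handed substrate keeps pace with the reaction: how far the product's excess at 12 min gets from its value without exchange to its value with instant exchange (above 80% keeps pace, below 20% hardly takes part, else lags behind)

My own reckoning reads the rates per molecule from the cedar run. Each product at 80.0 s is set against the mean of its substrate, and the gain of the left-handed pool between 30.0 s and 80.0 s against the mean lead of right-handed over left-handed substrate:

kL = 0.00649 s⁻¹

kR = 4.64 × 10⁻⁴ s⁻¹

crossing, cedar = 0.0171 s⁻¹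

Scaling the crossing with the racemization catalyst is a guess, and it gives a = 0.0342 s⁻¹ in the flask. Following one molecule to its end gives

excess = (kL − kR)/(kL + kR) × a/(a + h), with h = kL·kR/(kL + kR) = 4.33 × 10⁻⁴ s⁻¹

The crossing is measured against h, which is smaller than kL. The fork ratio a/h is 78.9, so the flask's excess is 85.5%, against 86.6% with instant exchange.

The forecast says 90% (76% to 97%), 86% (79% to 91%) and keeps pace, calling the crossing “far faster than reaction”.

The flask gives 93.1%, 86.3% and keeps pace, 96% of the way.

    reagent + free catalyst + left-handed substrate → free catalyst + left-handed product (k = 6.08 × 10⁶ M⁻² s⁻¹)
    reagent + free catalyst + right-handed substrate → free catalyst + right-handed product (k = 3.96 × 10⁵ M⁻² s⁻¹)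
    left-handed substrate + racemization catalyst ⇌ right-handed substrate + racemization catalyst, rate k3*[racemization catalyst]*[left-handed substrate] forward; the back reaction follows from the equilibrium constant (k = 3740 M⁻¹ s⁻¹)
    2 free catalyst ⇌ resting dimer (K = 59400 M⁻¹, k = 2510 M⁻¹ s⁻¹)
    gas ⇌ reagent, rate k5*(csat - [reagent]) (kL = 0.356 s⁻¹)

At 12.0 min the flask's substrates relax into each other by the crossing alone with a half-life of 0.221 min, while the two together fell from 28.0% of the charge at 6.00 min to 6.87% at 12.0 min. The forecast's range for the excess ends at 79%. The neighbour flask with 0.17 mol%, a quarter of the racemization catalyst, has a fork ratio of 19.2, which gives 82.3%, and it stands at 82.2%.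

Readings and results stem from a simulated flask for an exercise; scatter was added.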